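**Strategy.** The route rests on cutting the C21–C22 single bond in the middle of the all-E pentaene (C16–C25) of the 28-membered lactone ring (C1–C27 plus the ring oxygen). Both atoms are sp2 carbons of polyene arms, so an intramolecular Stille coupling of a seco-ester carrying a C16–C21 (E,E,E)-trienyl bromide and a C22–C25 (E,E)-dienyl stannane closes the macrolactone ring and completes the pentaene chromophore in one operation, after all ten stereocentres are in place. The seco-ester is assembled from a C2-symmetric C3–C11 dialdehyde by two aldol couplings (C12–C21 methyl ketone, C1–C2 butanoyl imide) and esterified with the C22–C27 stannyl dienol.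

Key step: step 19

Remark: locants C1–C27 are those of the macrolactone (C1 lactone carbonyl, C27 lactone carbinol carbon); (2R,3R)-2,3-dimethyloxirane, glutaconaldehyde potassium salt (KOCH=CH–CH=CH–CHO) and both N-acyl oxazolidinones are treated as catalogue compounds.

**Route**

Step 1
Reactants: 1 (2R,3R)-2,3-dimethyloxirane
Product: 2 (2R,3R)-3-methylpent-4-yn-2-ol
Conditions: LiC≡CH·H2NCH2CH2NH2, DMSO, rt
Reagents that add atoms: lithium acetylide–ethylenediamine complex, [Li+].[C-]#C.NCCN
Why: SN2 opening of the C2-symmetric trans-epoxide by acetylide (epoxide alkynylation) inverts the attacked carbon, which sets the syn C26/C27 pair, and the two homotopic ring carbons allow only one product.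

Step 2
Reactants: 2 (2R,3R)-3-methylpent-4-yn-2-ol
Product: 4 (2R,3R,4E)-5-iodo-3-methylpent-4-en-2-ol, via vinylstannane 3 (not isolated)
Conditions: Bu3SnH, PdCl2(PPh3)2 (cat.), THF, 0 °C; then I2, CH2Cl2, 0 °C
Reagents that add atoms: iodine, II
Why: Palladium-catalysed syn-hydrostannation places tin on the unhindered terminal carbon to give the E-vinylstannane, and iododestannylation replaces tin by iodine with retention of the E geometry.

Step 3
Reactants: 4 (2R,3R,4E)-5-iodo-3-methylpent-4-en-2-ol; 5 (E)-1,2-bis(tributylstannyl)ethene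
Product: 6 (2R,3R,4E,6E)-3-methyl-7-(tributylstannyl)hepta-4,6-dien-2-ol
Conditions: 5 (3 equiv), PdCl2(MeCN)2 (cat.), DMF, rt, dark
Reagents that add atoms: none
Why: Stille coupling of the vinyl iodide with one tin terminus of the excess bis-stannane proceeds with retention at both alkenes and should give the (4E,6E)-dienyl stannane, the excess suppressing a second coupling.

Step 4
Reactants: 7 glutaconaldehyde potassium salt
Product: 8 (2E,4E)-5-bromopenta-2,4-dienal
Conditions: PPh3, Br2, CH2Cl2, 0 °C to rt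
Reagents that add atoms: bromine (delivered as Ph3PBr2), BrBr
Why: Ph3PBr2 activates the enolate oxygen as an oxyphosphonium group that bromide displaces by addition–elimination (deoxybromination of a vinylogous carboxylate), giving the thermodynamically preferred E,E-bromodienal.

Step 5
Reactants: 8 (2E,4E)-5-bromopenta-2,4-dienal; 9 (triphenylphosphoranylidene)acetaldehyde
Product: 10 (2E,4E,6E)-7-bromohepta-2,4,6-trienal
Conditions: 9 (1 equiv), toluene, 60 °C
Reagents that add atoms: none
Why: Wittig olefination with the stabilised formyl ylide should form the new C=C bond with E geometry, and one equivalent limits further vinylogation of the product.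

Step 6
Reactants: 11 (4S)-4-benzyl-3-propanoyl-1,3-oxazolidin-2-one; 10 (2E,4E,6E)-7-bromohepta-2,4,6-trienal
Product: 13 (4S)-4-benzyl-3-[(2S,3R,4E,6E,8E)-9-bromo-3-hydroxy-2-methylnona-4,6,8-trienoyl]-1,3-oxazolidin-2-one, via boron enolate 12 (not isolated)
Conditions: Bu2BOTf, iPr2NEt, CH2Cl2, 0 °C; then 10, −78 to 0 °C; pH 7 buffer, MeOH, H2O2
Reagents that add atoms: none
Why: Evans syn-aldol reaction in which the Z-boron enolate adds through a chair Zimmerman–Traxler transition state on the face set by the benzyl auxiliary, fixing C14 and C15 (2S,3R in the adduct).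

Step 7
Reactants: 13 Evans adduct
Product: 14 (2S,3R,4E,6E,8E)-9-bromo-3-hydroxy-N-methoxy-N,2-dimethylnona-4,6,8-trienamide
Conditions: MeNH(OMe)·HCl, AlMe3, THF, −20 to 0 °C
Reagents that add atoms: N,O-dimethylhydroxylamine hydrochloride, CNOC.Cl
Why: Weinreb transamidation with the aluminium amide, assisted by the free β-hydroxyl, releases the auxiliary without touching the α-stereocentre.

Step 8
Reactants: 14 Weinreb amide
Product: 15 (2S,3R,4E,6E,8E)-9-bromo-3-(tert-butyldimethylsilyloxy)-N-methoxy-N,2-dimethylnona-4,6,8-trienamide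
Conditions: TBSOTf, 2,6-lutidine, CH2Cl2, −78 °C
Reagents that add atoms: tert-butyldimethylsilyl triflate, CC(C)(C)[Si](C)(C)OS(=O)(=O)C(F)(F)F
Why: Silylation with the silyl triflate under lutidine buffering protects the trienylic C15 alcohol without ionising it.

Step 9
Reactants: 15 silylated Weinreb amide
Product: 16 (3S,4R,5E,7E,9E)-10-bromo-4-(tert-butyldimethylsilyloxy)-3-methyldeca-5,7,9-trien-2-one (C12–C21 methyl ketone)
Conditions: MeMgBr, THF, −20 to 0 °C
Reagents that add atoms: methylmagnesium bromide, C[Mg]Br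
Why: Weinreb ketone synthesis in which the chelated tetrahedral intermediate stops at mono-addition, so the C13 methyl ketone should form without over-addition or epimerisation at C14 while the vinyl bromide stays inert to the Grignard reagent.

Step 10
Reactants: 17 pentanedial (freshly distilled anhydrous monomer)
Product: 18 (4S,8S)-undeca-1,10-diene-4,8-diol
Conditions: (+)-Ipc2BOMe [from (−)-α-pinene], allylMgBr, Et2O, 0 °C to rt; then 17, −78 °C; NaOH, H2O2
Reagents that add atoms: allylmagnesium bromide, C=CC[Mg]Br; B-allylbis(isopinocampheyl)borane made from it in the flask, C=CCB([C@H]1C[C@H]2C[C@@H]([C@@H]1C)C2(C)C)[C@H]1C[C@H]2C[C@@H]([C@@H]1C)C2(C)C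
Why: Two-fold Brown allylboration in which the allylborane of the (−)-α-pinene series adds to the Re face of each aldehyde group through a chair transition state, setting C5 and C9 (both S), while the second reagent-controlled addition enriches the C2-symmetric diol over the meso isomer.

Step 11
Reactants: 18 (4S,8S)-undeca-1,10-diene-4,8-diol
Product: 19 (4S,8S)-4,8-bis(tert-butyldimethylsilyloxy)undeca-1,10-diene
Conditions: TBSCl, imidazole, DMF, rt
Reagents that add atoms: tert-butyldimethylsilyl chloride, CC(C)(C)[Si](C)(C)Cl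
Why: Standard silylation of both secondary alcohols keeps the C2 symmetry and blocks O5 and O9 for the aldol steps.

Step 12
Reactants: 19 bis-silyl diene
Product: 20 (3S,7S)-3,7-bis(tert-butyldimethylsilyloxy)nonanedial (C3–C11 dialdehyde)
Conditions: O3, CH2Cl2, −78 °C; then PPh3, −78 °C to rt
Reagents that add atoms: ozone, [O-][O+]=O
Why: Ozonolysis with reductive work-up cleaves both terminal alkenes to the C3 and C11 aldehyde groups, and the β-silyloxy aldehydes should survive the neutral PPh3 work-up.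

Step 13
Reactants: 16 C12–C21 methyl ketone; 20 C3–C11 dialdehyde
Product: 22 C3–C21 hydroxy keto aldehyde (C3 aldehyde; 11-OH; 13-oxo; 5,9,15-tris-OTBS; C21 bromide), via boron enolate 21 (not isolated)
Conditions: (−)-Ipc2BCl, Et3N, Et2O, 0 °C; then 20 (3 equiv), −78 to −20 °C; MeOH, pH 7 buffer, H2O2, 0 °C
Reagents that add atoms: none
Why: Paterson boron aldol reaction in which kinetic enolisation occurs at the methyl group (C12), the excess of the homotopic dialdehyde favours addition to one terminus only, and the (−)-Ipc ligands direct the methyl ketone enolate to the aldehyde Re face to set C11 (S), the sense also preferred by the C14 methyl group (1,4-syn) while the C15 silyl ether exerts no opposing 1,5-effect.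

Step 14
Reactants: 22 C3–C21 hydroxy keto aldehyde; 23 (4S)-4-benzyl-3-butanoyl-1,3-oxazolidin-2-one
Product: 25 C1–C21 imide (N-acyl oxazolidinone; 2-ethyl; 3,11-diol; 13-oxo; 5,9,15-tris-OTBS; C21 bromide), via boron enolate 24 (not isolated)
Conditions: 23 (3 equiv), Bu2BOTf (slightly less than 23), iPr2NEt, CH2Cl2, 0 °C; then 22, −78 to 0 °C; pH 7 buffer, MeOH, H2O2
Reagents that add atoms: none
Why: Evans syn-aldol reaction of the remaining C3 aldehyde in which the auxiliary-controlled Z-boron enolate sets C2 (S) and C3 (R) regardless of the existing centres, boron enolates do not add to the C13 ketone, and one equivalent of enolate is sacrificed to the free C11 hydroxyl.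

Step 15
Reactants: 25 C1–C21 imide
Product: 26 C1–C21 triol imide (3,11,13-triol; 5,9,15-tris-OTBS; C21 bromide)
Conditions: Me4NBH(OAc)3, MeCN/AcOH, −30 to −20 °C
Reagents that add atoms: none
Why: Evans–Saksena reduction in which the C11 hydroxyl exchanges onto boron and delivers hydride intramolecularly through a chair transition state to give the 11,13-anti diol (C13 R), while the β-hydroxy imide is not reduced.

Step 16
Reactants: 26 C1–C21 triol imide
Product: 27 fully silylated C1–C21 imide (3,11,13-tris-OTES; 5,9,15-tris-OTBS; C21 bromide)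
Conditions: TESOTf, 2,6-lutidine, CH2Cl2, −78 to 0 °C
Reagents that add atoms: triethylsilyl triflate, CC[Si](CC)(CC)OS(=O)(=O)C(F)(F)F
Why: Triethylsilyl triflate silylates all three secondary hydroxyls (O3, O11, O13), giving a fully masked chain that carries fluoride-labile groups only.

Step 17
Reactants: 27 fully silylated C1–C21 imide
Product: 29 C1–C21 carboxylic acid (3,11,13-tris-OTES; 5,9,15-tris-OTBS; C21 bromide), via peroxy acid 28 (not isolated)
Conditions: LiOH, H2O2, THF/H2O, 0 °C; then Na2SO3; dilute HCl to pH 4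
Reagents that add atoms: lithium hydroperoxide (from LiOH and H2O2), [Li+].[O-]O
Why: Lithium hydroperoxide attacks the exocyclic imide carbonyl selectively (Evans auxiliary cleavage) and sulfite reduces the peroxy acid, so the C1 acid should be released without epimerising C2 or eliminating the β-silyloxy group.

Step 18
Reactants: 29 C1–C21 carboxylic acid; 6 (2R,3R,4E,6E)-3-methyl-7-(tributylstannyl)hepta-4,6-dien-2-ol
Product: 31 seco-ester (C1 ester of O27; C21 trienyl bromide; C22 dienyl tributylstannane; six silyl ethers), via mixed anhydride 30 (not isolated)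
Conditions: 2,4,6-Cl3C6H2COCl, Et3N, THF, rt; then 6, DMAP, toluene, rt to 40 °C
Reagents that add atoms: none
Why: Yamaguchi esterification through the mixed anhydride and the acyl pyridinium salt acylates the hindered C27 alcohol, and the dienyl stannane tolerates the buffered, non-acidic conditions.

Step 19
Reactants: 31 seco-ester
Product: 32 hexasilyl macrolactone (28-membered ring; all-E C16–C25 pentaene; 3,11,13-tris-OTES; 5,9,15-tris-OTBS)
Conditions: Pd2(dba)3 (10 mol %), AsPh3, iPr2NEt, DMF/THF, 1 mM, 45 °C, dark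
Reagents that add atoms: none
Why: Intramolecular Stille (Migita–Kosugi–Stille) coupling in which zerovalent palladium inserts into the C21–Br bond of the trienyl bromide, the C22 dienyl stannane transmetalates to the divalent palladium centre and reductive elimination forms the C21–C22 sp2–sp2 bond, each event with retention of alkene geometry. The closest known reaction type is the Stille macrocyclisation used to close polyene macrolactones. The one ring closed is the 28-membered lactone ring (C1–C27 and the lactone oxygen), closed end-to-end between the two terminal sp2 carbons, so no exo/endo alternative exists. No stereocentre is created; the E geometry at C20=C21 and C22=C23 is inherited from the bromide and the stannane, which completes the all-E pentaene C16–C25. The step needs ring closure to outrun intermolecular coupling, homocoupling and protodestannylation, which is secured by 1 mM dilution, by the rigid all-E triene and diene arms that cannot form small rings, and by the weakly bound AsPh3 ligand that accelerates the transmetalation.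

Step 20
Reactants: 32 hexasilyl macrolactone
Product: 33 target macrolide (CNP0382847.1)
Conditions: HF·pyridine, pyridine, THF, 0 °C to rt, dark
Reagents that add atoms: none
Why: Buffered HF·pyridine cleaves all six silyl ethers (three TES, three TBS) by fluoride attack at silicon, and the pyridine buffer should keep the pentaenylic C15–O bond from ionising.

**Compound list**

1 | (2R,3R)-2,3-dimethyloxirane | C[C@H]1O[C@@H]1C | starting material
2 | (2R,3R)-3-methylpent-4-yn-2-ol | O[C@H](C)[C@H](C)C#C | intermediate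
3 | (2R,3R,4E)-3-methyl-5-(tributylstannyl)pent-4-en-2-ol (formed in the flask) | O[C@H](C)[C@H](C)/C=C/[Sn](CCCC)(CCCC)CCCC | intermediate
4 | (2R,3R,4E)-5-iodo-3-methylpent-4-en-2-ol | O[C@H](C)[C@H](C)/C=C/I | intermediate
5 | (E)-1,2-bis(tributylstannyl)ethene | CCCC[Sn](CCCC)(CCCC)/C=C/[Sn](CCCC)(CCCC)CCCC | starting material
6 | (2R,3R,4E,6E)-3-methyl-7-(tributylstannyl)hepta-4,6-dien-2-ol | O[C@H](C)[C@H](C)/C=C/C=C/[Sn](CCCC)(CCCC)CCCC | intermediate
7 | glutaconaldehyde potassium salt | [K+].[O-]/C=C/C=C/C=O | starting material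
8 | (2E,4E)-5-bromopenta-2,4-dienal | O=C/C=C/C=C/Br | intermediate
9 | (triphenylphosphoranylidene)acetaldehyde | O=CC=P(c1ccccc1)(c1ccccc1)c1ccccc1 | starting material
10 | (2E,4E,6E)-7-bromohepta-2,4,6-trienal | O=C/C=C/C=C/C=C/Br | intermediate
11 | (4S)-4-benzyl-3-propanoyl-1,3-oxazolidin-2-one | CCC(=O)N1[C@@H](Cc2ccccc2)COC1=O | starting material
12 | dibutylboron (Z)-enolate of 11 (formed in the flask) | CCCCB(CCCC)O/C(=C\C)N1[C@@H](Cc2ccccc2)COC1=O | intermediate
13 | (4S)-4-benzyl-3-[(2S,3R,4E,6E,8E)-9-bromo-3-hydroxy-2-methylnona-4,6,8-trienoyl]-1,3-oxazolidin-2-one | Br/C=C/C=C/C=C/[C@@H](O)[C@H](C)C(=O)N1[C@@H](Cc2ccccc2)COC1=O | intermediate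
14 | (2S,3R,4E,6E,8E)-9-bromo-3-hydroxy-N-methoxy-N,2-dimethylnona-4,6,8-trienamide | Br/C=C/C=C/C=C/[C@@H](O)[C@H](C)C(=O)N(C)OC | intermediate
15 | (2S,3R,4E,6E,8E)-9-bromo-3-(tert-butyldimethylsilyloxy)-N-methoxy-N,2-dimethylnona-4,6,8-trienamide | Br/C=C/C=C/C=C/[C@@H](O[Si](C)(C)C(C)(C)C)[C@H](C)C(=O)N(C)OC | intermediate
16 | (3S,4R,5E,7E,9E)-10-bromo-4-(tert-butyldimethylsilyloxy)-3-methyldeca-5,7,9-trien-2-one | Br/C=C/C=C/C=C/[C@@H](O[Si](C)(C)C(C)(C)C)[C@H](C)C(C)=O | intermediate
17 | pentanedial (glutaraldehyde) | O=CCCCC=O | starting material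
18 | (4S,8S)-undeca-1,10-diene-4,8-diol | C=CC[C@@H](O)CCC[C@H](O)CC=C | intermediate
19 | (4S,8S)-4,8-bis(tert-butyldimethylsilyloxy)undeca-1,10-diene | C=CC[C@@H](O[Si](C)(C)C(C)(C)C)CCC[C@H](O[Si](C)(C)C(C)(C)C)CC=C | intermediate
20 | (3S,7S)-3,7-bis(tert-butyldimethylsilyloxy)nonanedial | O=CC[C@@H](O[Si](C)(C)C(C)(C)C)CCC[C@H](O[Si](C)(C)C(C)(C)C)CC=O | intermediate
21 | enol bis(isopinocampheyl)borinate of 16, (+)-α-pinene series (formed in the flask) | Br/C=C/C=C/C=C/[C@@H](O[Si](C)(C)C(C)(C)C)[C@H](C)C(=C)OB([C@@H]1C[C@@H]2C[C@H]([C@H]1C)C2(C)C)[C@@H]1C[C@@H]2C[C@H]([C@H]1C)C2(C)C | intermediate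
22 | C3–C21 hydroxy keto aldehyde (C3 aldehyde, 11-OH, 13-oxo, 5,9,15-tris-OTBS, C21 bromide; centres arranged as in the target) | Br/C=C/C=C/C=C/[C@@H](O[Si](C)(C)C(C)(C)C)[C@H](C)C(=O)C[C@@H](O)C[C@@H](O[Si](C)(C)C(C)(C)C)CCC[C@H](O[Si](C)(C)C(C)(C)C)CC=O | intermediate
23 | (4S)-4-benzyl-3-butanoyl-1,3-oxazolidin-2-one | CCCC(=O)N1[C@@H](Cc2ccccc2)COC1=O | starting material
24 | dibutylboron (Z)-enolate of 23 (formed in the flask) | CCCCB(CCCC)O/C(=C\CC)N1[C@@H](Cc2ccccc2)COC1=O | intermediate
25 | C1–C21 imide (N-acyl (S)-4-benzyloxazolidinone, 2-ethyl, 3,11-diol, 13-oxo, 5,9,15-tris-OTBS, C21 bromide; centres as in the target) | Br/C=C/C=C/C=C/[C@@H](O[Si](C)(C)C(C)(C)C)[C@H](C)C(=O)C[C@@H](O)C[C@@H](O[Si](C)(C)C(C)(C)C)CCC[C@H](O[Si](C)(C)C(C)(C)C)C[C@@H](O)[C@H](CC)C(=O)N1[C@@H](Cc2ccccc2)COC1=O | intermediate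
26 | C1–C21 triol imide (3,11,13-triol, 5,9,15-tris-OTBS, C21 bromide; centres as in the target) | Br/C=C/C=C/C=C/[C@@H](O[Si](C)(C)C(C)(C)C)[C@H](C)[C@H](O)C[C@@H](O)C[C@@H](O[Si](C)(C)C(C)(C)C)CCC[C@H](O[Si](C)(C)C(C)(C)C)C[C@@H](O)[C@H](CC)C(=O)N1[C@@H](Cc2ccccc2)COC1=O | intermediate
27 | fully silylated C1–C21 imide (3,11,13-tris-OTES, 5,9,15-tris-OTBS, C21 bromide) | Br/C=C/C=C/C=C/[C@@H](O[Si](C)(C)C(C)(C)C)[C@H](C)[C@H](O[Si](CC)(CC)CC)C[C@@H](O[Si](CC)(CC)CC)C[C@@H](O[Si](C)(C)C(C)(C)C)CCC[C@H](O[Si](C)(C)C(C)(C)C)C[C@@H](O[Si](CC)(CC)CC)[C@H](CC)C(=O)N1[C@@H](Cc2ccccc2)COC1=O | intermediate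
28 | C1–C21 peroxy acid (formed in the flask; silyl groups as in 27) | Br/C=C/C=C/C=C/[C@@H](O[Si](C)(C)C(C)(C)C)[C@H](C)[C@H](O[Si](CC)(CC)CC)C[C@@H](O[Si](CC)(CC)CC)C[C@@H](O[Si](C)(C)C(C)(C)C)CCC[C@H](O[Si](C)(C)C(C)(C)C)C[C@@H](O[Si](CC)(CC)CC)[C@H](CC)C(=O)OO | intermediate
29 | C1–C21 carboxylic acid (silyl groups as in 27, C21 bromide) | Br/C=C/C=C/C=C/[C@@H](O[Si](C)(C)C(C)(C)C)[C@H](C)[C@H](O[Si](CC)(CC)CC)C[C@@H](O[Si](CC)(CC)CC)C[C@@H](O[Si](C)(C)C(C)(C)C)CCC[C@H](O[Si](C)(C)C(C)(C)C)C[C@@H](O[Si](CC)(CC)CC)[C@H](CC)C(=O)O | intermediate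
30 | mixed anhydride of 29 with 2,4,6-trichlorobenzoic acid (formed in the flask) | Br/C=C/C=C/C=C/[C@@H](O[Si](C)(C)C(C)(C)C)[C@H](C)[C@H](O[Si](CC)(CC)CC)C[C@@H](O[Si](CC)(CC)CC)C[C@@H](O[Si](C)(C)C(C)(C)C)CCC[C@H](O[Si](C)(C)C(C)(C)C)C[C@@H](O[Si](CC)(CC)CC)[C@H](CC)C(=O)OC(=O)c1c(Cl)cc(Cl)cc1Cl | intermediate
31 | seco-ester (ester of acid 29 with O27 of dienol 6; C21 trienyl bromide and C22 dienyl tributylstannane) | Br/C=C/C=C/C=C/[C@@H](O[Si](C)(C)C(C)(C)C)[C@H](C)[C@H](O[Si](CC)(CC)CC)C[C@@H](O[Si](CC)(CC)CC)C[C@@H](O[Si](C)(C)C(C)(C)C)CCC[C@H](O[Si](C)(C)C(C)(C)C)C[C@@H](O[Si](CC)(CC)CC)[C@H](CC)C(=O)O[C@H](C)[C@H](C)/C=C/C=C/[Sn](CCCC)(CCCC)CCCC | intermediate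
32 | hexasilyl macrolactone (target with OTES at C3, C11, C13 and OTBS at C5, C9, C15) | CC[C@@H]1C(=O)O[C@H](C)[C@H](C)/C=C/C=C/C=C/C=C/C=C/[C@@H](O[Si](C)(C)C(C)(C)C)[C@H](C)[C@H](O[Si](CC)(CC)CC)C[C@@H](O[Si](CC)(CC)CC)C[C@@H](O[Si](C)(C)C(C)(C)C)CCC[C@H](O[Si](C)(C)C(C)(C)C)C[C@H]1O[Si](CC)(CC)CC | intermediate
33 | target macrolide CNP0382847.1 (2S,3R,5S,9S,11S,13R,14R,15R,26R,27R; all-E pentaene) | CC[C@@H]1C(=O)O[C@H](C)[C@H](C)/C=C/C=C/C=C/C=C/C=C/[C@@H](O)[C@H](C)[C@H](O)C[C@@H](O)C[C@@H](O)CCC[C@H](O)C[C@H]1O | target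

**Step count and risk**

Total steps: 20. Longest linear sequence: 14 steps (steps 4–9 and 13–20).

Steps most likely to fail:

1. Step 19 (Stille macrocyclisation). Ring closure may lose out to intermolecular coupling and oligomerisation, oxidative addition into the trienyl bromide may be slow, and the dienyl stannane may be protodestannylated or homocoupled before it reaches the palladium centre. The fallback closes the same C21–C22 bond by a Suzuki–Miyaura coupling. It sets out from vinylstannane 3 (isolated here instead of being iodinated) and from acid 29 and comes back at macrolactone 32. Stille coupling of 3 with commercial (E)-(2-bromovinyl)boronic acid MIDA ester (Pd2(dba)3, AsPh3, DMF, rt) should give the dienyl MIDA boronate alcohol F1. Yamaguchi esterification of 29 with F1 should give the boronate seco-ester F2. Slow-release Suzuki–Miyaura macrocyclisation (Pd(OAc)2, SPhos, aqueous K3PO4, THF, 45 °C, high dilution) then joins C22 to the C21 bromide and gives 32.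

2. Step 13 (aldol union with the dialdehyde). The enolate may add to both aldehyde termini, and facial discrimination at C11 may be incomplete while the valuable ketone is the limiting partner. The fallback reverses the order of the two aldol couplings; it sets out from dialdehyde 20 and comes back at imide 27. Excess 20 is first desymmetrised with the inexpensive boron enolate 24 (Evans syn-aldol) to the hydroxy imide aldehyde F3, which is silylated (TESOTf, 2,6-lutidine, −78 °C) to the O3-TES aldehyde F4. The boron enolate 21 of ketone 16 then meets a single aldehyde group at 1:1 stoichiometry and should give the β-hydroxy ketone F5. Reduction with Me4NBH(OAc)3 gives the 11,13-anti diol F6, and TESOTf converts F6 into 27.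

3. Step 20 (global desilylation). During the long exposure needed for six silyl ethers the pentaenylic C15–O bond may ionise, the lactone may translactonise, or the hindered ethers may be cleaved only in part. The fallback removes the silyl groups before the pentaene exists and closes the ring afterwards; it sets out from acid 29 and vinyl iodide 4 and comes back at target 33. Yamaguchi esterification of 29 with 4 gives the bis-halide seco-ester F7, and HF·pyridine/pyridine in THF gives the hexaol bis-halide F8, which carries only a triene. Treatment of F8 with bis-stannane 5 (1.1 equiv, PdCl2(MeCN)2, iPr2NEt, DMF/THF, high dilution) should couple the more reactive vinyl iodide first, giving the dienyl stannane F9 in the flask. F9 then closes the C21–C22 bond onto the trienyl bromide and gives 33 directly.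

**Further compounds**

F1 | step 19 | (2R,3R,4E,6E)-3-methyl-7-(MIDA-boryl)hepta-4,6-dien-2-ol | O[C@H](C)[C@H](C)/C=C/C=C/B1OC(=O)CN(C)CC(=O)O1
F2 | step 19 | seco-ester of acid 29 with F1 (C21 trienyl bromide, C22 dienyl MIDA boronate) | Br/C=C/C=C/C=C/[C@@H](O[Si](C)(C)C(C)(C)C)[C@H](C)[C@H](O[Si](CC)(CC)CC)C[C@@H](O[Si](CC)(CC)CC)C[C@@H](O[Si](C)(C)C(C)(C)C)CCC[C@H](O[Si](C)(C)C(C)(C)C)C[C@@H](O[Si](CC)(CC)CC)[C@H](CC)C(=O)O[C@H](C)[C@H](C)/C=C/C=C/B1OC(=O)CN(C)CC(=O)O1
F3 | step 13 | C1–C11 hydroxy imide aldehyde (2-ethyl, 3-OH, 5,9-bis-OTBS, C11 aldehyde) | O=CC[C@@H](O[Si](C)(C)C(C)(C)C)CCC[C@H](O[Si](C)(C)C(C)(C)C)C[C@@H](O)[C@H](CC)C(=O)N1[C@@H](Cc2ccccc2)COC1=O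
F4 | step 13 | C1–C11 imide aldehyde, O3-TES ether | O=CC[C@@H](O[Si](C)(C)C(C)(C)C)CCC[C@H](O[Si](C)(C)C(C)(C)C)C[C@@H](O[Si](CC)(CC)CC)[C@H](CC)C(=O)N1[C@@H](Cc2ccccc2)COC1=O
F5 | step 13 | C1–C21 imide (11-OH, 13-oxo, 3-OTES, 5,9,15-tris-OTBS, C21 bromide) | Br/C=C/C=C/C=C/[C@@H](O[Si](C)(C)C(C)(C)C)[C@H](C)C(=O)C[C@@H](O)C[C@@H](O[Si](C)(C)C(C)(C)C)CCC[C@H](O[Si](C)(C)C(C)(C)C)C[C@@H](O[Si](CC)(CC)CC)[C@H](CC)C(=O)N1[C@@H](Cc2ccccc2)COC1=O
F6 | step 13 | C1–C21 imide (11,13-anti diol, 3-OTES, 5,9,15-tris-OTBS, C21 bromide) | Br/C=C/C=C/C=C/[C@@H](O[Si](C)(C)C(C)(C)C)[C@H](C)[C@H](O)C[C@@H](O)C[C@@H](O[Si](C)(C)C(C)(C)C)CCC[C@H](O[Si](C)(C)C(C)(C)C)C[C@@H](O[Si](CC)(CC)CC)[C@H](CC)C(=O)N1[C@@H](Cc2ccccc2)COC1=O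
F7 | step 20 | bis-halide seco-ester of acid 29 with vinyl iodide 4 (six silyl ethers) | Br/C=C/C=C/C=C/[C@@H](O[Si](C)(C)C(C)(C)C)[C@H](C)[C@H](O[Si](CC)(CC)CC)C[C@@H](O[Si](CC)(CC)CC)C[C@@H](O[Si](C)(C)C(C)(C)C)CCC[C@H](O[Si](C)(C)C(C)(C)C)C[C@@H](O[Si](CC)(CC)CC)[C@H](CC)C(=O)O[C@H](C)[C@H](C)/C=C/I
F8 | step 20 | hexaol bis-halide seco-ester (C21 bromide, C24 iodide) | Br/C=C/C=C/C=C/[C@@H](O)[C@H](C)[C@H](O)C[C@@H](O)C[C@@H](O)CCC[C@H](O)C[C@@H](O)[C@H](CC)C(=O)O[C@H](C)[C@H](C)/C=C/I
F9 | step 20 | hexaol seco-ester with C22 dienyl tributylstannane and C21 bromide (formed in the flask, not isolated) | Br/C=C/C=C/C=C/[C@@H](O)[C@H](C)[C@H](O)C[C@@H](O)C[C@@H](O)CCC[C@H](O)C[C@@H](O)[C@H](CC)C(=O)O[C@H](C)[C@H](C)/C=C/C=C/[Sn](CCCC)(CCCC)CCCC
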